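**Strategy.** The depsidone is cut at its two inter-ring C–O bonds (diaryl ether and seven-membered lactone), giving an A-ring fluoro aldehyde and the hexasubstituted phthalide ring B. Ring B is built in one operation: light converts a vinyl diazo keto ester into an ester-bearing vinylketene, which adds a siloxyalkyne; 4π opening and 6π closure then deliver the benzene ring with four new C–C bonds. The step exploits the B-ring pattern in which the carbon bearing the depside ester oxygen lies between the CH2OH carbon and the diaryl-ether oxygen carbon, with OH meta and the lactone C=O para. The precursor is a 2-diazo-3-oxopent-4-enoate carrying a benzyl-protected β-alkoxyvinyl unit.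

Key step: step 7

**Remarks on the chemistry**
- The target SMILES contains no stereogenic element; the compound is achiral and no enantiocontrol is needed. The two sp3-containing intermediates of step 7 are racemic and transient.
- Protecting groups follow the origin of each oxygen. Both oxygens delivered by the vinyl unit carry benzyl, so one hydrogenolysis frees the ether phenol and closes the phthalide. Both oxygens delivered by the alkyne, and the A-ring carboxyl, carry silicon-based groups and are freed together by fluoride at the end; no hydrogenolysis is then needed on the electron-rich hydroxymethyl arene. The two phenols that must be free at or after lactonisation carry MOM.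
- The diaryl ether is made before the lactone. An aryl ester could migrate between the two adjacent B-ring phenol oxygens under base, so the regiochemistry is fixed by having only one of them free at the ether-forming stage.

**Route**

Step 1
Reactants: 1 methyl 3-(benzyloxy)propanoate
Product: 3 methyl (2E)-3-(benzyloxy)-2-[(benzyloxy)methyl]prop-2-enoate, via sodium formyl enolate 2 (not isolated)
Conditions: NaH, HCO2Me, THF, 0 °C → rt; evaporate; BnBr, DMF, rt
Reagents that add atoms: methyl formate COC=O; benzyl bromide BrCc1ccccc1; sodium hydride [Na+].[H-] (sodium of 2 only)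
Why: Crossed Claisen formylation at the only enolisable carbon gives the stabilised enolate 2, which is O-benzylated (Williamson alkylation in DMF) because its carbon terminus is fully substituted; the E isomer (OBn trans to the ester) is the expected thermodynamic product, and the geometry is in any case lost on aromatisation in step 7.

Step 2
Reactants: 3 methyl (2E)-3-(benzyloxy)-2-[(benzyloxy)methyl]prop-2-enoate
Product: 4 (2E)-3-(benzyloxy)-2-[(benzyloxy)methyl]prop-2-enoic acid
Conditions: LiOH·H2O, THF/MeOH/H2O, 45 °C; then 1 M HCl to pH 3, 0 °C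
Reagents that add atoms: lithium hydroxide [Li+].[OH-]
Why: Ester saponification; β-alkoxyacrylates are vinylogous carbonates that tolerate hydroxide and brief mild acidification, as in the standard preparation of 3-alkoxyacrylic acids.

Step 3
Reactants: 4 (2E)-3-(benzyloxy)-2-[(benzyloxy)methyl]prop-2-enoic acid
Product: 6 methyl (4E)-5-(benzyloxy)-4-[(benzyloxy)methyl]-3-oxopent-4-enoate, via acyl imidazolide 5 (not isolated)
Conditions: CDI, THF, rt; then Mg(O2CCH2CO2Me)2, THF, 45 °C; aq. HCl work-up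
Reagents that add atoms: magnesium bis(3-methoxy-3-oxopropanoate) COC(=O)CC(=O)[O-].COC(=O)CC(=O)[O-].[Mg+2]; 1,1'-carbonyldiimidazole O=C(n1ccnc1)n1ccnc1 (imidazolyl group of 5 only)
Why: Masamune–Brooks homologation: the acyl imidazolide C-acylates the magnesium enolate of the malonate half ester and decarboxylation gives the β-keto ester under near-neutral conditions that leave the enol ether intact.

Step 4
Reactants: 6 methyl (4E)-5-(benzyloxy)-4-[(benzyloxy)methyl]-3-oxopent-4-enoate
Product: 7 methyl (4E)-5-(benzyloxy)-4-[(benzyloxy)methyl]-2-diazo-3-oxopent-4-enoate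
Conditions: p-ABSA, Et3N, MeCN, 0 °C → rt
Reagents that add atoms: 4-acetamidobenzenesulfonyl azide CC(=O)Nc1ccc(cc1)S(=O)(=O)N=[N+]=[N-]
Why: Regitz diazo transfer to the doubly activated methylene of a β-keto ester.

Step 5
Reactants: 8 prop-2-yn-1-ol
Product: 9 tert-butyl(diphenyl)(prop-2-yn-1-yloxy)silane
Conditions: TBDPSCl, imidazole, DMF, rt
Reagents that add atoms: tert-butyl(chloro)diphenylsilane CC(C)(C)[Si](Cl)(c1ccccc1)c1ccccc1
Why: Standard silylation of a primary alcohol; TBDPS is chosen to outlast the later acid step.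

Step 6
Reactants: 9 tert-butyl(diphenyl)(prop-2-yn-1-yloxy)silane
Product: 11 tert-butyl(diphenyl)[(3-{[tri(propan-2-yl)silyl]oxy}prop-2-yn-1-yl)oxy]silane, via lithium ynolate 10 (not isolated)
Conditions: LiHMDS (2.2 equiv), t-BuOOH, THF, −78 → 0 °C; then TIPSOTf, −78 → 0 °C
Reagents that add atoms: tert-butyl hydroperoxide CC(C)(C)OO; triisopropylsilyl trifluoromethanesulfonate CC(C)[Si](C(C)C)(C(C)C)OS(=O)(=O)C(F)(F)F; lithium bis(trimethylsilyl)amide [Li+].C[Si](C)(C)[N-][Si](C)(C)C (lithium of 10 only)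
Why: Julia–Kozmin siloxyalkyne synthesis: the lithium acetylide is oxidised by lithium tert-butyl peroxide to the ynolate, which the silyl triflate traps on oxygen.

Step 7
Reactants: 7 methyl (4E)-5-(benzyloxy)-4-[(benzyloxy)methyl]-2-diazo-3-oxopent-4-enoate; 11 tert-butyl(diphenyl)[(3-{[tri(propan-2-yl)silyl]oxy}prop-2-yn-1-yl)oxy]silane
Product: 16 methyl 3-(benzyloxy)-2-[(benzyloxy)methyl]-5-({[tert-butyl(diphenyl)silyl]oxy}methyl)-4-hydroxy-6-{[tri(propan-2-yl)silyl]oxy}benzoate, via vinylketene 12 (not isolated), via vinylcyclobutenone 13 (not isolated), via dienylketene 14 (not isolated), via cyclohexadienone 15 (not isolated)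
Conditions: 11 (1.5 equiv), hν (300 nm, Pyrex), ClCH2CH2Cl, 20 °C; then 80 °C
Reagents that add atoms: none
Why: Proposed new method: excitation of 7 expels N2 and the vinyl group on the ketone side migrates (Wolff rearrangement) to give the methoxycarbonyl vinylketene 12, whose carbonyl carbon is attacked by the nucleophilic alkyne carbon of 11 (the one bearing CH2OTBDPS) to close cyclobutenone 13; the closest known reaction type is the photochemical vinylketene benzannulation of vinyl diazo ketones with siloxyalkynes, which has not been shown for a 2-diazo-3-oxo ester with a β-alkoxyvinyl group. On warming, 13 opens by reversible conrotatory 4π electrocyclic cleavage to dienylketene 14, and the benzene ring closes by thermal disrotatory 6π electrocyclisation to 15, which tautomerises to phenol 16. No stereocentre remains in the product. The whole substitution pattern depends on the [2+2] regiochemistry, which the polarisation of the ynol ether dictates, and on vinyl rather than methoxy migration in the Wolff step, which is the normal preference of diazo β-keto esters because alkoxy groups migrate poorly. The E enol ether places the benzyloxy group outward in 14, so the closing terminus carries only an inward hydrogen, and because ring opening of 13 is reversible the rotamer with the vinyl group cis to the ketene is drained. Benzyl and silyl ethers are inert to light and heat here, and the excess of 11 should intercept the electrophilic ketene before it dimerises.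

Step 8
Reactants: 16 methyl 3-(benzyloxy)-2-[(benzyloxy)methyl]-5-({[tert-butyl(diphenyl)silyl]oxy}methyl)-4-hydroxy-6-{[tri(propan-2-yl)silyl]oxy}benzoate
Product: 17 methyl 3-(benzyloxy)-2-[(benzyloxy)methyl]-5-({[tert-butyl(diphenyl)silyl]oxy}methyl)-4-(methoxymethoxy)-6-{[tri(propan-2-yl)silyl]oxy}benzoate
Conditions: MOMCl, i-Pr2NEt, CH2Cl2, 0 → 40 °C
Reagents that add atoms: chloromethyl methyl ether COCCl
Why: Alkylation of the only free phenol as its MOM acetal; an alkyl-type group is used because an acyl or silyl group could migrate to the neighbouring oxygen once that is unmasked.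

Step 9
Reactants: 17 methyl 3-(benzyloxy)-2-[(benzyloxy)methyl]-5-({[tert-butyl(diphenyl)silyl]oxy}methyl)-4-(methoxymethoxy)-6-{[tri(propan-2-yl)silyl]oxy}benzoate
Product: 19 6-({[tert-butyl(diphenyl)silyl]oxy}methyl)-4-hydroxy-5-(methoxymethoxy)-7-{[tri(propan-2-yl)silyl]oxy}-2-benzofuran-1(3H)-one, via hydroxy ester 18 (not isolated)
Conditions: H2 (1 atm), 10% Pd/C, EtOAc, rt; filter; then Et3N (cat.), PhMe, 50 °C
Reagents that add atoms: none
Why: Hydrogenolysis cleaves both benzyl ethers at the unhindered PhCH2–O bonds, and the freed benzylic alcohol lactonises onto the ortho methyl ester to the five-membered phthalide.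

Step 10
Reactants: 20 3-fluoro-5-methylphenol
Product: 21 4-bromo-3-fluoro-5-methylphenol
Conditions: NBS, MeCN, −10 °C → rt
Reagents that add atoms: N-bromosuccinimide O=C1CCC(=O)N1Br
Why: Electrophilic aromatic bromination, expected para to the hydroxyl as with other 3,5-disubstituted phenols under NBS in MeCN.

Step 11
Reactants: 21 4-bromo-3-fluoro-5-methylphenol
Product: 22 2-bromo-1-fluoro-5-(methoxymethoxy)-3-methylbenzene
Conditions: MOMCl, i-Pr2NEt, CH2Cl2, 0 °C → rt
Reagents that add atoms: chloromethyl methyl ether COCCl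
Why: Phenol protection as the MOM ether, which also serves as the directing group for step 12.

Step 12
Reactants: 22 2-bromo-1-fluoro-5-(methoxymethoxy)-3-methylbenzene
Product: 24 2-(trimethylsilyl)ethyl 3-bromo-2-fluoro-6-(methoxymethoxy)-4-methylbenzoate, via aryllithium 23 (not isolated)
Conditions: LDA, THF, −78 °C; then ClCO2CH2CH2SiMe3, −78 °C
Reagents that add atoms: 2-(trimethylsilyl)ethyl chloroformate C[Si](C)(C)CCOC(Cl)=O; lithium diisopropylamide [Li+].CC(C)[N-]C(C)C (lithium of 23 only)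
Why: Directed ortho-metalation: the amide base removes the proton flanked by F and OMOM without exchanging the bromide, and the aryllithium is acylated by the chloroformate.

Step 13
Reactants: 24 2-(trimethylsilyl)ethyl 3-bromo-2-fluoro-6-(methoxymethoxy)-4-methylbenzoate
Product: 26 2-(trimethylsilyl)ethyl 2-fluoro-3-formyl-6-(methoxymethoxy)-4-methylbenzoate, via arylmagnesium chloride 25 (not isolated)
Conditions: i-PrMgCl·LiCl, THF, −20 °C; then DMF, −20 °C → rt; aq. NH4Cl
Reagents that add atoms: N,N-dimethylformamide CN(C)C=O; isopropylmagnesium chloride CC(C)[Mg]Cl (MgCl of 25 only)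
Why: Knochel bromine–magnesium exchange, accelerated by the ortho fluorine and tolerated by the hindered ester at low temperature, followed by Bouveault formylation.

Step 14
Reactants: 19 6-({[tert-butyl(diphenyl)silyl]oxy}methyl)-4-hydroxy-5-(methoxymethoxy)-7-{[tri(propan-2-yl)silyl]oxy}-2-benzofuran-1(3H)-one; 26 2-(trimethylsilyl)ethyl 2-fluoro-3-formyl-6-(methoxymethoxy)-4-methylbenzoate
Product: 27 2-(trimethylsilyl)ethyl 2-{[6-({[tert-butyl(diphenyl)silyl]oxy}methyl)-5-(methoxymethoxy)-1-oxo-7-{[tri(propan-2-yl)silyl]oxy}-1,3-dihydro-2-benzofuran-4-yl]oxy}-3-formyl-6-(methoxymethoxy)-4-methylbenzoate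
Conditions: K2CO3 (anhydrous), DMF, 65 °C
Reagents that add atoms: none
Why: Nucleophilic aromatic substitution (SNAr) of a fluoride activated by a coplanar ortho formyl group and an ortho ester; only the 4-OH of 19 is free, so the protecting-group pattern fixes which oxygen becomes the ether.

Step 15
Reactants: 27 2-(trimethylsilyl)ethyl 2-{[6-({[tert-butyl(diphenyl)silyl]oxy}methyl)-5-(methoxymethoxy)-1-oxo-7-{[tri(propan-2-yl)silyl]oxy}-1,3-dihydro-2-benzofuran-4-yl]oxy}-3-formyl-6-(methoxymethoxy)-4-methylbenzoate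
Product: 28 2-{[6-({[tert-butyl(diphenyl)silyl]oxy}methyl)-5-(methoxymethoxy)-1-oxo-7-{[tri(propan-2-yl)silyl]oxy}-1,3-dihydro-2-benzofuran-4-yl]oxy}-4-(methoxymethoxy)-6-methyl-3-{[2-(trimethylsilyl)ethoxy]carbonyl}benzoic acid
Conditions: NaClO2, NaH2PO4, 2-methyl-2-butene, t-BuOH/THF/H2O, 0 °C → rt
Reagents that add atoms: sodium chlorite [Na+].[O-]Cl=O
Why: Pinnick oxidation, which handles hindered aryl aldehydes and leaves acetals, silyl ethers and esters untouched at buffered pH.

Step 16
Reactants: 28 2-{[6-({[tert-butyl(diphenyl)silyl]oxy}methyl)-5-(methoxymethoxy)-1-oxo-7-{[tri(propan-2-yl)silyl]oxy}-1,3-dihydro-2-benzofuran-4-yl]oxy}-4-(methoxymethoxy)-6-methyl-3-{[2-(trimethylsilyl)ethoxy]carbonyl}benzoic acid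
Product: 29 2-{[6-({[tert-butyl(diphenyl)silyl]oxy}methyl)-5-hydroxy-1-oxo-7-{[tri(propan-2-yl)silyl]oxy}-1,3-dihydro-2-benzofuran-4-yl]oxy}-4-hydroxy-6-methyl-3-{[2-(trimethylsilyl)ethoxy]carbonyl}benzoic acid
Conditions: 3 M HCl (aq), THF/i-PrOH, 40 °C
Reagents that add atoms: none
Why: Acid hydrolysis of the two aryl MOM acetals; the aryl TIPS ether, the TBDPS ether and the silylethyl ester should resist dilute aqueous HCl.

Step 17
Reactants: 29 2-{[6-({[tert-butyl(diphenyl)silyl]oxy}methyl)-5-hydroxy-1-oxo-7-{[tri(propan-2-yl)silyl]oxy}-1,3-dihydro-2-benzofuran-4-yl]oxy}-4-hydroxy-6-methyl-3-{[2-(trimethylsilyl)ethoxy]carbonyl}benzoic acid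
Product: 30 the silyl-protected depsidone: the target with its CO2H as the 2-(trimethylsilyl)ethyl ester, its B-ring phenol as the TIPS ether and its CH2OH as the TBDPS ether
Conditions: DCC, DMAP (cat.), CH2Cl2 (0.005 M), rt
Reagents that add atoms: none
Why: Steglich-type lactonisation to the seven-membered depsidone ring; the B-ring phenol next to the ether oxygen is the only hydroxyl that can reach the activated carboxyl intramolecularly, and the A-ring phenol is a deactivated salicylate OH.

Step 18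
Reactants: 30 the silyl-protected depsidone
Product: 31 conneotricone
Conditions: TBAF, AcOH, THF, 0 °C → rt; acidic work-up (pH 3)
Reagents that add atoms: none
Why: Fluoride cleaves the aryl and alkyl silyl ethers and fragments the 2-(trimethylsilyl)ethyl ester by β-elimination; acetic acid buffering is meant to protect the aryl lactone and the phthalide from basic fluoride.

**Compound list**

1 | methyl 3-(benzyloxy)propanoate | COC(=O)CCOCc1ccccc1 | starting material
2 | sodium 2-[(benzyloxy)methyl]-3-methoxy-3-oxoprop-1-en-1-olate (sodium formyl enolate) | COC(=O)C(COCc1ccccc1)=C[O-].[Na+] | intermediate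
3 | methyl (2E)-3-(benzyloxy)-2-[(benzyloxy)methyl]prop-2-enoate | COC(=O)/C(COCc1ccccc1)=C/OCc1ccccc1 | intermediate
4 | (2E)-3-(benzyloxy)-2-[(benzyloxy)methyl]prop-2-enoic acid | OC(=O)/C(COCc1ccccc1)=C/OCc1ccccc1 | intermediate
5 | (2E)-3-(benzyloxy)-2-[(benzyloxy)methyl]-1-(1H-imidazol-1-yl)prop-2-en-1-one (acyl imidazolide) | O=C(n1ccnc1)/C(COCc1ccccc1)=C/OCc1ccccc1 | intermediate
6 | methyl (4E)-5-(benzyloxy)-4-[(benzyloxy)methyl]-3-oxopent-4-enoate | COC(=O)CC(=O)/C(COCc1ccccc1)=C/OCc1ccccc1 | intermediate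
7 | methyl (4E)-5-(benzyloxy)-4-[(benzyloxy)methyl]-2-diazo-3-oxopent-4-enoate | COC(=O)C(=[N+]=[N-])C(=O)/C(COCc1ccccc1)=C/OCc1ccccc1 | intermediate
8 | prop-2-yn-1-ol | C#CCO | starting material
9 | tert-butyl(diphenyl)(prop-2-yn-1-yloxy)silane | C#CCO[Si](c1ccccc1)(c1ccccc1)C(C)(C)C | intermediate
10 | lithium 3-{[tert-butyl(diphenyl)silyl]oxy}prop-1-yn-1-olate (lithium ynolate) | [Li+].[O-]C#CCO[Si](c1ccccc1)(c1ccccc1)C(C)(C)C | intermediate
11 | tert-butyl(diphenyl)[(3-{[tri(propan-2-yl)silyl]oxy}prop-2-yn-1-yl)oxy]silane | CC(C)[Si](C(C)C)(C(C)C)OC#CCO[Si](c1ccccc1)(c1ccccc1)C(C)(C)C | intermediate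
12 | methyl (3Z)-4-(benzyloxy)-3-[(benzyloxy)methyl]-2-(oxomethylidene)but-3-enoate (vinylketene; benzyloxy trans to the ketene-bearing carbon) | COC(=O)C(=C=O)/C(COCc1ccccc1)=C/OCc1ccccc1 | intermediate
13 | methyl 1-{(Z)-2-(benzyloxy)-1-[(benzyloxy)methyl]ethenyl}-3-({[tert-butyl(diphenyl)silyl]oxy}methyl)-4-oxo-2-{[tri(propan-2-yl)silyl]oxy}cyclobut-2-ene-1-carboxylate (vinylcyclobutenone, racemic) | COC(=O)C1(/C(COCc2ccccc2)=C/OCc2ccccc2)C(=O)C(CO[Si](c2ccccc2)(c2ccccc2)C(C)(C)C)=C1O[Si](C(C)C)(C(C)C)C(C)C | intermediate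
14 | methyl (2Z)-2-{(Z)-2-(benzyloxy)-1-[(benzyloxy)methyl]ethenyl}-4-({[tert-butyl(diphenyl)silyl]oxy}methyl)-5-oxo-3-{[tri(propan-2-yl)silyl]oxy}penta-2,4-dienoate (dienylketene; vinyl group cis to the ketene-bearing carbon) | O=C=C(CO[Si](c1ccccc1)(c1ccccc1)C(C)(C)C)/C(O[Si](C(C)C)(C(C)C)C(C)C)=C(C(=O)OC)\C(COCc1ccccc1)=C\OCc1ccccc1 | intermediate
15 | methyl 3-(benzyloxy)-2-[(benzyloxy)methyl]-5-({[tert-butyl(diphenyl)silyl]oxy}methyl)-4-oxo-6-{[tri(propan-2-yl)silyl]oxy}cyclohexa-1,5-diene-1-carboxylate (cyclohexadienone, racemic) | O=C1C(CO[Si](c2ccccc2)(c2ccccc2)C(C)(C)C)=C(O[Si](C(C)C)(C(C)C)C(C)C)C(C(=O)OC)=C(COCc2ccccc2)C1OCc1ccccc1 | intermediate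
16 | methyl 3-(benzyloxy)-2-[(benzyloxy)methyl]-5-({[tert-butyl(diphenyl)silyl]oxy}methyl)-4-hydroxy-6-{[tri(propan-2-yl)silyl]oxy}benzoate | COC(=O)c1c(O[Si](C(C)C)(C(C)C)C(C)C)c(CO[Si](c2ccccc2)(c2ccccc2)C(C)(C)C)c(O)c(OCc2ccccc2)c1COCc1ccccc1 | intermediate
17 | methyl 3-(benzyloxy)-2-[(benzyloxy)methyl]-5-({[tert-butyl(diphenyl)silyl]oxy}methyl)-4-(methoxymethoxy)-6-{[tri(propan-2-yl)silyl]oxy}benzoate | COC(=O)c1c(O[Si](C(C)C)(C(C)C)C(C)C)c(CO[Si](c2ccccc2)(c2ccccc2)C(C)(C)C)c(OCOC)c(OCc2ccccc2)c1COCc1ccccc1 | intermediate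
18 | methyl 5-({[tert-butyl(diphenyl)silyl]oxy}methyl)-3-hydroxy-2-(hydroxymethyl)-4-(methoxymethoxy)-6-{[tri(propan-2-yl)silyl]oxy}benzoate (hydroxy ester) | COC(=O)c1c(O[Si](C(C)C)(C(C)C)C(C)C)c(CO[Si](c2ccccc2)(c2ccccc2)C(C)(C)C)c(OCOC)c(O)c1CO | intermediate
19 | 6-({[tert-butyl(diphenyl)silyl]oxy}methyl)-4-hydroxy-5-(methoxymethoxy)-7-{[tri(propan-2-yl)silyl]oxy}-2-benzofuran-1(3H)-one | COCOc1c(O)c2COC(=O)c2c(O[Si](C(C)C)(C(C)C)C(C)C)c1CO[Si](c1ccccc1)(c1ccccc1)C(C)(C)C | intermediate
20 | 3-fluoro-5-methylphenol | Cc1cc(O)cc(F)c1 | starting material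
21 | 4-bromo-3-fluoro-5-methylphenol | Cc1cc(O)cc(F)c1Br | intermediate
22 | 2-bromo-1-fluoro-5-(methoxymethoxy)-3-methylbenzene | COCOc1cc(C)c(Br)c(F)c1 | intermediate
23 | [3-bromo-2-fluoro-6-(methoxymethoxy)-4-methylphenyl]lithium (aryllithium) | [Li]c1c(OCOC)cc(C)c(Br)c1F | intermediate
24 | 2-(trimethylsilyl)ethyl 3-bromo-2-fluoro-6-(methoxymethoxy)-4-methylbenzoate | COCOc1cc(C)c(Br)c(F)c1C(=O)OCC[Si](C)(C)C | intermediate
25 | chloro[2-fluoro-4-(methoxymethoxy)-6-methyl-3-{[2-(trimethylsilyl)ethoxy]carbonyl}phenyl]magnesium (arylmagnesium chloride) | Cl[Mg]c1c(C)cc(OCOC)c(C(=O)OCC[Si](C)(C)C)c1F | intermediate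
26 | 2-(trimethylsilyl)ethyl 2-fluoro-3-formyl-6-(methoxymethoxy)-4-methylbenzoate | COCOc1cc(C)c(C=O)c(F)c1C(=O)OCC[Si](C)(C)C | intermediate
27 | 2-(trimethylsilyl)ethyl 2-{[6-({[tert-butyl(diphenyl)silyl]oxy}methyl)-5-(methoxymethoxy)-1-oxo-7-{[tri(propan-2-yl)silyl]oxy}-1,3-dihydro-2-benzofuran-4-yl]oxy}-3-formyl-6-(methoxymethoxy)-4-methylbenzoate | Cc1cc(OCOC)c(C(=O)OCC[Si](C)(C)C)c(Oc2c(OCOC)c(CO[Si](c4ccccc4)(c4ccccc4)C(C)(C)C)c(O[Si](C(C)C)(C(C)C)C(C)C)c3C(=O)OCc23)c1C=O | intermediate
28 | 2-{[6-({[tert-butyl(diphenyl)silyl]oxy}methyl)-5-(methoxymethoxy)-1-oxo-7-{[tri(propan-2-yl)silyl]oxy}-1,3-dihydro-2-benzofuran-4-yl]oxy}-4-(methoxymethoxy)-6-methyl-3-{[2-(trimethylsilyl)ethoxy]carbonyl}benzoic acid | Cc1cc(OCOC)c(C(=O)OCC[Si](C)(C)C)c(Oc2c(OCOC)c(CO[Si](c4ccccc4)(c4ccccc4)C(C)(C)C)c(O[Si](C(C)C)(C(C)C)C(C)C)c3C(=O)OCc23)c1C(=O)O | intermediate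
29 | 2-{[6-({[tert-butyl(diphenyl)silyl]oxy}methyl)-5-hydroxy-1-oxo-7-{[tri(propan-2-yl)silyl]oxy}-1,3-dihydro-2-benzofuran-4-yl]oxy}-4-hydroxy-6-methyl-3-{[2-(trimethylsilyl)ethoxy]carbonyl}benzoic acid | Cc1cc(O)c(C(=O)OCC[Si](C)(C)C)c(Oc2c(O)c(CO[Si](c4ccccc4)(c4ccccc4)C(C)(C)C)c(O[Si](C(C)C)(C(C)C)C(C)C)c3C(=O)OCc23)c1C(=O)O | intermediate
30 | silyl-protected depsidone: the target with CO2H as 2-(trimethylsilyl)ethyl ester, the B-ring phenol as TIPS ether and CH2OH as TBDPS ether | Cc1cc(O)c(C(=O)OCC[Si](C)(C)C)c2c1C(=O)Oc1c(CO[Si](c4ccccc4)(c4ccccc4)C(C)(C)C)c(O[Si](C(C)C)(C(C)C)C(C)C)c3c(c1O2)COC3=O | intermediate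
31 | conneotricone (achiral) | Cc1cc(O)c(C(=O)O)c2c1C(=O)Oc1c(CO)c(O)c3c(c1O2)COC3=O | target

**Step count.** Total: 18 steps. Longest linear sequence: 12 steps (steps 1–4, 7–9, 14–18).

**Steps most likely to fail**

Step 7 (proposed new method). The ketene–ynol ether zwitterion may close through the ester oxygen instead of carbon (pyranone formation), the congested [2+2] at the fully substituted ketene carbon may be slow enough for ketene dimerisation to take over, or methoxy may migrate in place of vinyl. Fallback, by known chemistry, with the ester installed after the ring is made: it sets out from acid 4 and returns at 17. Oxalyl chloride with catalytic DMF converts 4 into (2E)-3-(benzyloxy)-2-[(benzyloxy)methyl]prop-2-enoyl chloride F1. Trimethylsilyldiazomethane then gives the vinyl diazomethyl ketone (3E)-4-(benzyloxy)-3-[(benzyloxy)methyl]-1-diazobut-3-en-2-one F2, a substrate of the class for which the photochemical benzannulation with siloxyalkynes is established. Irradiation of F2 with 11, then heating, gives 2-(benzyloxy)-3-[(benzyloxy)methyl]-6-({[tert-butyl(diphenyl)silyl]oxy}methyl)-5-{[tri(propan-2-yl)silyl]oxy}phenol F3, whose only unsubstituted ring carbon is para to the hydroxyl. NBS brominates that position to give the 4-bromophenol F4, and MOMCl/i-Pr2NEt gives the MOM ether F5. Bromine–lithium exchange (n-BuLi, −78 °C) and methyl chloroformate then give 17.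

Step 14. Substitution may be slow because both partners are ortho,ortho-disubstituted, and the fluoride released may start to strip the B-ring aryl silyl ether. Fallback with the bond order inverted (ester first, ether closed intramolecularly): it sets out from 16 and 26 and returns at 30. Pinnick oxidation of 26 gives 2-fluoro-4-(methoxymethoxy)-6-methyl-3-{[2-(trimethylsilyl)ethoxy]carbonyl}benzoic acid F6. DCC/DMAP couples it to the free phenol of 16 to give the depside ester F7. Hydrogenolysis and lactonisation as in step 9 give the phthalide phenol F8, whose phenoxide (K2CO3, DMF) displaces the now neighbouring fluoride to form the seven-membered ring of the MOM-protected depsidone F9. Acid hydrolysis of the remaining MOM ether gives 30. This order is held in reserve because an aryl ester can migrate between the two adjacent phenol oxygens under base, which makes the regiochemistry of the closure less secure than in the main line.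

Step 18. Basic fluoride may open or transacylate the aryl lactone once the neighbouring benzylic alkoxide is freed, and buffered fluoride may cleave the silylethyl ester only slowly. Fallback without basic fluoride, in two stages: it sets out from 30 and returns at 31. TFA in CH2Cl2 at 0 °C cleaves the 2-(trimethylsilyl)ethyl ester by acidolysis while both silyl ethers still mask the benzylic alcohol and the phenol, giving the bis-silyl depsidone acid F10. HF·pyridine in THF/pyridine then removes the TIPS and TBDPS ethers to give 31.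

**Further compounds**

F1 | step 7 | (2E)-3-(benzyloxy)-2-[(benzyloxy)methyl]prop-2-enoyl chloride | ClC(=O)/C(COCc1ccccc1)=C/OCc1ccccc1
F2 | step 7 | (3E)-4-(benzyloxy)-3-[(benzyloxy)methyl]-1-diazobut-3-en-2-one | [N-]=[N+]=CC(=O)/C(COCc1ccccc1)=C/OCc1ccccc1
F3 | step 7 | 2-(benzyloxy)-3-[(benzyloxy)methyl]-6-({[tert-butyl(diphenyl)silyl]oxy}methyl)-5-{[tri(propan-2-yl)silyl]oxy}phenol | Oc1c(CO[Si](c2ccccc2)(c2ccccc2)C(C)(C)C)c(O[Si](C(C)C)(C(C)C)C(C)C)cc(COCc2ccccc2)c1OCc1ccccc1
F4 | step 7 | 2-(benzyloxy)-3-[(benzyloxy)methyl]-4-bromo-6-({[tert-butyl(diphenyl)silyl]oxy}methyl)-5-{[tri(propan-2-yl)silyl]oxy}phenol | Oc1c(CO[Si](c2ccccc2)(c2ccccc2)C(C)(C)C)c(O[Si](C(C)C)(C(C)C)C(C)C)c(Br)c(COCc2ccccc2)c1OCc1ccccc1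
F5 | step 7 | MOM ether of F4: 2-(benzyloxy)-3-[(benzyloxy)methyl]-4-bromo-6-({[tert-butyl(diphenyl)silyl]oxy}methyl)-1-(methoxymethoxy)-5-{[tri(propan-2-yl)silyl]oxy}benzene | COCOc1c(CO[Si](c2ccccc2)(c2ccccc2)C(C)(C)C)c(O[Si](C(C)C)(C(C)C)C(C)C)c(Br)c(COCc2ccccc2)c1OCc1ccccc1
F6 | step 14 | 2-fluoro-4-(methoxymethoxy)-6-methyl-3-{[2-(trimethylsilyl)ethoxy]carbonyl}benzoic acid | Cc1cc(OCOC)c(C(=O)OCC[Si](C)(C)C)c(F)c1C(=O)O
F7 | step 14 | depside ester: the phenol oxygen of 16 acylated by F6 | COC(=O)c1c(O[Si](C(C)C)(C(C)C)C(C)C)c(CO[Si](c2ccccc2)(c2ccccc2)C(C)(C)C)c(OC(=O)c2c(C)cc(OCOC)c(C(=O)OCC[Si](C)(C)C)c2F)c(OCc2ccccc2)c1COCc1ccccc1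
F8 | step 14 | phthalide phenol depside: 6-({[tert-butyl(diphenyl)silyl]oxy}methyl)-4-hydroxy-1-oxo-7-{[tri(propan-2-yl)silyl]oxy}-1,3-dihydro-2-benzofuran-5-yl ester of F6 | Cc1cc(OCOC)c(C(=O)OCC[Si](C)(C)C)c(F)c1C(=O)Oc1c(CO[Si](c2ccccc2)(c2ccccc2)C(C)(C)C)c(O[Si](C(C)C)(C(C)C)C(C)C)c2C(=O)OCc2c1O
F9 | step 14 | MOM-protected depsidone: compound 30 with its A-ring phenol as the methoxymethyl ether | Cc1cc(OCOC)c(C(=O)OCC[Si](C)(C)C)c2c1C(=O)Oc1c(CO[Si](c4ccccc4)(c4ccccc4)C(C)(C)C)c(O[Si](C(C)C)(C(C)C)C(C)C)c3c(c1O2)COC3=O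
F10 | step 18 | bis-silyl depsidone acid: the target with the B-ring phenol as TIPS ether and CH2OH as TBDPS ether | Cc1cc(O)c(C(=O)O)c2c1C(=O)Oc1c(CO[Si](c4ccccc4)(c4ccccc4)C(C)(C)C)c(O[Si](C(C)C)(C(C)C)C(C)C)c3c(c1O2)COC3=O
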